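**Retrosynthetic overview**

1. Quinone: target ⇐ selective hydrolysis of the methoxy group next to the side chain ⇐ 2,5-dimethoxyquinone ⇐ oxidative demethylation of a 3-alkyl-1,2,4,5-tetramethoxybenzene; this ring is bought as the arene and only unveiled at the end.
2. Cyclohexene ring (numbered C1 stereocentre, C2 methyl-bearing carbon, C3 alkene CH, C4, C5, C6 gem-dimethyl carbon): (S)-C1–H and the C2=C3 alkene are set together by reductive 1,3-transposition of an (R)-allylic alcohol (OH on C3, alkene C1=C2), itself made by asymmetric reduction of the enone.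
3. Enone ⇐ alkylative carbonyl transposition: the side-chain organolithium (E-alkene by alkyne carboalumination, arene attached by aryl–allyl coupling) adds to the C1 carbonyl of the mono enol ether of 2,4,4-trimethylcyclohexane-1,3-dione.
4. Ring construction (the only one, first in the route): this dione ⇐ 2-methylpentan-3-one + methyl acrylate in a one-flask Michael–Claisen [3+3] annulation that makes ring bonds C5–C6 and C2–C3.
5. Enabling feature: C1 and C3 are 1,3-related across the methyl-bearing C2, and C1 has the quaternary C6 as its other neighbour, so with oxygen on C1 and C3 the ring is a 2-methyl-1,3-dione. Its acidic C2–H makes the annulation self-correcting, and both oxygens are spent later (C1–O in the fragment union, C3–O for asymmetric induction and then removed).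

Key step: step 1

**Route**

Step 1
Reactants: 1 2-methylpentan-3-one; 2 methyl acrylate
Product: 4 2,4,4-trimethylcyclohexane-1,3-dione, via Michael adduct 3 (not isolated)
Conditions: KOtBu (1.1 equiv), THF, 0 °C → reflux; then 1 M HCl
Reagents that add atoms: none
Why: KOtBu equilibrates the two enolates of 1, the isopropyl-side enolate adds to the β-carbon of 2 (Michael step, quaternary carbon to CH2 bond), proton transfer gives the ethyl-side enolate of 3, whose carbon attacks the ester carbonyl with loss of methoxide (Claisen step, CH(CH3) to C=O bond), and the 1,3-diketone is deprotonated at once to its diketonate. The closest known reaction type is the Michael–Claisen [3+3] condensation of simple ketones with acrylic esters to cyclohexane-1,3-diones, here run on an ethyl isopropyl ketone. The one ring is closed in the second event as a 6-exo-trig (Dieckmann-type) attack of an enolate carbon on the ester carbonyl, the first bond having been made intermolecularly. The only new stereocentre, C2 of 4, is not controlled and need not be, because it is enolisable and becomes trigonal in step 2. The selectivity needed is constitutional (conjugate addition at the isopropyl carbon, acylation at the ethyl carbon) and the substrate secures it thermodynamically: only this pairing leaves a hydrogen between the two carbonyl groups, so only 4 is drained as the stable diketonate, whereas adducts made through the ethyl carbon can only close to a non-enolisable 2,2-disubstituted dione and should be returned to the pool by retro-Claisen and retro-Michael steps.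

Step 2
Reactants: 4 2,4,4-trimethylcyclohexane-1,3-dione
Product: 5 3-(2-methylpropoxy)-2,6,6-trimethylcyclohex-2-en-1-one
Conditions: 2-methylpropan-1-ol, TsOH·H2O (cat.), toluene, reflux, Dean–Stark trap
Reagents that add atoms: 2-methylpropan-1-ol, CC(C)CO
Why: Acid-catalysed enol etherification of a cyclic 1,3-dione with azeotropic removal of water is a standard reaction, and the alcohol should attack the carbonyl remote from the quaternary carbon so that the hindered carbonyl (future ring C1) survives as the ketone of the vinylogous ester, the former C2 stereocentre becoming planar.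

Step 3
Reactants: 6 tert-butyl(but-3-yn-1-yloxy)dimethylsilane
Product: 9 (2E)-5-{[tert-butyl(dimethyl)silyl]oxy}-3-methylpent-2-en-1-ol, via alkenylalane 7 (not isolated), via lithium alkenylalanate 8 (not isolated)
Conditions: AlMe3 (2 equiv), Cp2ZrCl2 (cat.), CH2Cl2, 0 °C → rt; n-BuLi, THF, −78 °C; (CH2O)n, → rt; then 1 M HCl
Reagents that add atoms: trimethylaluminium, C[Al](C)C; formaldehyde (as paraformaldehyde), C=O
Why: Negishi carboalumination adds CH3 and aluminium syn across the alkyne under zirconocene catalysis with aluminium on the terminal carbon, and the alanate made with n-BuLi transfers the alkenyl group to formaldehyde with retention, so the trisubstituted alkene is formed as the (E) isomer only.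

Step 4
Reactants: 9 (2E)-5-{[tert-butyl(dimethyl)silyl]oxy}-3-methylpent-2-en-1-ol
Product: 10 tert-butyl{[(3E)-5-bromo-3-methylpent-3-en-1-yl]oxy}dimethylsilane
Conditions: CBr4, PPh3, CH2Cl2, 0 °C
Reagents that add atoms: tetrabromomethane, BrC(Br)(Br)Br
Why: Appel bromination converts the primary allylic alcohol into the bromide through the alkoxyphosphonium ion under neutral conditions that leave the silyl ether and the alkene geometry untouched.

Step 5
Reactants: 11 1,2,4,5-tetramethoxybenzene; 10 tert-butyl{[(3E)-5-bromo-3-methylpent-3-en-1-yl]oxy}dimethylsilane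
Product: 14 tert-butyl(dimethyl){[(3E)-3-methyl-5-(2,3,5,6-tetramethoxyphenyl)pent-3-en-1-yl]oxy}silane, via aryllithium 12 (not isolated), via arylcopper 13 (not isolated)
Conditions: n-BuLi, TMEDA, THF, 0 °C; CuBr·SMe2, −40 °C; then 10, −40 → 0 °C
Reagents that add atoms: none
Why: Ortho-lithiation between two methoxy groups followed by transmetalation gives an arylcopper that substitutes the primary allylic bromide directly (SN2) rather than at the fully substituted γ-carbon, which keeps the (E)-alkene and gives the linear aryl–allyl product.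

Step 6
Reactants: 14 tert-butyl(dimethyl){[(3E)-3-methyl-5-(2,3,5,6-tetramethoxyphenyl)pent-3-en-1-yl]oxy}silane
Product: 15 (3E)-3-methyl-5-(2,3,5,6-tetramethoxyphenyl)pent-3-en-1-ol
Conditions: Bu4NF, THF, 0 °C → rt
Reagents that add atoms: none
Why: Fluoride cleaves the silyl ether through pentacoordinate silicon without touching any other group (standard desilylation).

Step 7
Reactants: 15 (3E)-3-methyl-5-(2,3,5,6-tetramethoxyphenyl)pent-3-en-1-ol
Product: 16 3-[(2E)-5-iodo-3-methylpent-2-en-1-yl]-1,2,4,5-tetramethoxybenzene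
Conditions: I2, PPh3, imidazole, CH2Cl2, 0 °C → rt
Reagents that add atoms: iodine, II
Why: The PPh3–I2–imidazole (Appel-type) iodination displaces the activated primary hydroxyl by iodide in an SN2 step under buffered conditions that the electron-rich arene and the alkene tolerate.

Step 8
Reactants: 16 3-[(2E)-5-iodo-3-methylpent-2-en-1-yl]-1,2,4,5-tetramethoxybenzene; 5 3-(2-methylpropoxy)-2,6,6-trimethylcyclohex-2-en-1-one
Product: 19 2,4,4-trimethyl-3-[(3E)-3-methyl-5-(2,3,5,6-tetramethoxyphenyl)pent-3-en-1-yl]cyclohex-2-en-1-one, via alkyllithium 17 (not isolated), via tertiary carbinol 18 (not isolated)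
Conditions: t-BuLi (2.1 equiv), Et2O–pentane, −78 °C; then 5, THF, −78 → 0 °C; then 2 M HCl, THF, rt
Reagents that add atoms: water, O
Why: Iodine–lithium exchange gives the primary alkyllithium, which can only add in 1,2-fashion to the non-enolisable ketone of 5, and aqueous acid then hydrolyses the enol ether and expels the tertiary hydroxyl to give the transposed enone (Stork–Danheiser alkylative carbonyl transposition), the carbinol stereocentre of 18 being lost in this step.

Step 9
Reactants: 19 2,4,4-trimethyl-3-[(3E)-3-methyl-5-(2,3,5,6-tetramethoxyphenyl)pent-3-en-1-yl]cyclohex-2-en-1-one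
Product: 20 (1R)-2,4,4-trimethyl-3-[(3E)-3-methyl-5-(2,3,5,6-tetramethoxyphenyl)pent-3-en-1-yl]cyclohex-2-en-1-ol
Conditions: (S)-2-methyl-CBS-oxazaborolidine (20 mol %), catecholborane, toluene, −78 → −40 °C; then MeOH, aq. NaOH
Reagents that add atoms: none
Why: In the Corey–Bakshi–Shibata reduction the ketone should bind to the boron of the (S)-oxazaborolidine with its bulky, fully substituted alkenyl arm away from the catalyst so that hydride is delivered to one face and the (R)-carbinol results, while catecholborane at low temperature leaves the side-chain alkene untouched.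

Step 10
Reactants: 20 (1R)-2,4,4-trimethyl-3-[(3E)-3-methyl-5-(2,3,5,6-tetramethoxyphenyl)pent-3-en-1-yl]cyclohex-2-en-1-ol
Product: 23 1,2,4,5-tetramethoxy-3-[(2E)-3-methyl-5-[(1S)-2,6,6-trimethylcyclohex-2-en-1-yl]pent-2-en-1-yl]benzene, via sulfonylhydrazine 21 (not isolated), via allylic diazene 22 (not isolated)
Conditions: 2-nitrobenzenesulfonylhydrazide, PPh3, diethyl azodicarboxylate, THF, −30 °C; then 23 °C
Reagents that add atoms: none
Why: Myers reductive 1,3-transposition: Mitsunobu substitution by the sulfonylhydrazide inverts the carbinol carbon, loss of arenesulfinic acid gives the allylic diazene, and its suprafacial retro-ene loss of N2 places hydrogen on ring C1 on the face opposite to the original hydroxyl, which turns (R)-20 into the (S)-configured stereocentre and fixes the alkene at C2=C3.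

Step 11
Reactants: 23 1,2,4,5-tetramethoxy-3-[(2E)-3-methyl-5-[(1S)-2,6,6-trimethylcyclohex-2-en-1-yl]pent-2-en-1-yl]benzene
Product: 24 2,5-dimethoxy-3-[(2E)-3-methyl-5-[(1S)-2,6,6-trimethylcyclohex-2-en-1-yl]pent-2-en-1-yl]cyclohexa-2,5-diene-1,4-dione
Conditions: (NH4)2Ce(NO3)6 (2.5 equiv), MeCN–H2O, 0 °C
Reagents that add atoms: water, O
Why: Oxidative demethylation of the para-dimethoxyarene by the one-electron oxidant tetravalent cerium in aqueous acetonitrile gives the quinone, both para pairs of methoxy groups leading to the same 2,5-dimethoxyquinone because the ring is symmetric about the alkyl-bearing carbon, and the stereocentre and the alkenes should survive the short, cold reaction.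

Step 12
Reactants: 24 2,5-dimethoxy-3-[(2E)-3-methyl-5-[(1S)-2,6,6-trimethylcyclohex-2-en-1-yl]pent-2-en-1-yl]cyclohexa-2,5-diene-1,4-dione
Product: 25 2-hydroxy-5-methoxy-3-[(2E)-3-methyl-5-[(1S)-2,6,6-trimethylcyclohex-2-en-1-yl]pent-2-en-1-yl]cyclohexa-2,5-diene-1,4-dione
Conditions: aq. HClO4, THF, 0 °C → rt
Reagents that add atoms: water, O
Why: Acid-mediated addition–elimination hydrolysis of a vinylogous ester should take place selectively at the methoxy group that flanks the alkyl chain, as is known for 3-alkyl-2,5-dimethoxy-1,4-benzoquinones, because this enone arm is the more basic one and its methoxy group is pushed out of conjugation by the side chain, whereas the remote methoxy group stays.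

**Compound list**

1 | 2-methylpentan-3-one | CCC(=O)C(C)C | starting material
2 | methyl acrylate | C=CC(=O)OC | starting material
3 | methyl 4,4-dimethyl-5-oxoheptanoate (Michael adduct, present as its enolate) | CCC(=O)C(C)(C)CCC(=O)OC | intermediate
4 | 2,4,4-trimethylcyclohexane-1,3-dione | CC1C(=O)CCC(C)(C)C1=O | intermediate
5 | 3-(2-methylpropoxy)-2,6,6-trimethylcyclohex-2-en-1-one | CC1=C(OCC(C)C)CCC(C)(C)C1=O | intermediate
6 | tert-butyl(but-3-yn-1-yloxy)dimethylsilane | C#CCCO[Si](C)(C)C(C)(C)C | starting material
7 | [(1E)-4-{[tert-butyl(dimethyl)silyl]oxy}-2-methylbut-1-en-1-yl]dimethylalumane | C[Al](C)/C=C(\C)CCO[Si](C)(C)C(C)(C)C | intermediate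
8 | lithium butyl[(1E)-4-{[tert-butyl(dimethyl)silyl]oxy}-2-methylbut-1-en-1-yl]dimethylaluminate | [Li+].CCCC[Al-](C)(C)/C=C(\C)CCO[Si](C)(C)C(C)(C)C | intermediate
9 | (2E)-5-{[tert-butyl(dimethyl)silyl]oxy}-3-methylpent-2-en-1-ol | OC/C=C(\C)CCO[Si](C)(C)C(C)(C)C | intermediate
10 | tert-butyl{[(3E)-5-bromo-3-methylpent-3-en-1-yl]oxy}dimethylsilane | BrC/C=C(\C)CCO[Si](C)(C)C(C)(C)C | intermediate
11 | 1,2,4,5-tetramethoxybenzene | COc1cc(OC)c(OC)cc1OC | starting material
12 | (2,3,5,6-tetramethoxyphenyl)lithium | [Li]c1c(OC)c(OC)cc(OC)c1OC | intermediate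
13 | (2,3,5,6-tetramethoxyphenyl)copper | [Cu]c1c(OC)c(OC)cc(OC)c1OC | intermediate
14 | tert-butyl(dimethyl){[(3E)-3-methyl-5-(2,3,5,6-tetramethoxyphenyl)pent-3-en-1-yl]oxy}silane | COc1cc(OC)c(OC)c(C/C=C(\C)CCO[Si](C)(C)C(C)(C)C)c1OC | intermediate
15 | (3E)-3-methyl-5-(2,3,5,6-tetramethoxyphenyl)pent-3-en-1-ol | COc1cc(OC)c(OC)c(C/C=C(\C)CCO)c1OC | intermediate
16 | 3-[(2E)-5-iodo-3-methylpent-2-en-1-yl]-1,2,4,5-tetramethoxybenzene | COc1cc(OC)c(OC)c(C/C=C(\C)CCI)c1OC | intermediate
17 | [(3E)-3-methyl-5-(2,3,5,6-tetramethoxyphenyl)pent-3-en-1-yl]lithium | COc1cc(OC)c(OC)c(C/C=C(\C)CC[Li])c1OC | intermediate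
18 | 3-(2-methylpropoxy)-2,6,6-trimethyl-1-[(3E)-3-methyl-5-(2,3,5,6-tetramethoxyphenyl)pent-3-en-1-yl]cyclohex-2-en-1-ol (racemic, formed as its lithium alkoxide) | COc1cc(OC)c(OC)c(C/C=C(\C)CCC2(O)C(C)=C(OCC(C)C)CCC2(C)C)c1OC | intermediate
19 | 2,4,4-trimethyl-3-[(3E)-3-methyl-5-(2,3,5,6-tetramethoxyphenyl)pent-3-en-1-yl]cyclohex-2-en-1-one | COc1cc(OC)c(OC)c(C/C=C(\C)CCC2=C(C)C(=O)CCC2(C)C)c1OC | intermediate
20 | (1R)-2,4,4-trimethyl-3-[(3E)-3-methyl-5-(2,3,5,6-tetramethoxyphenyl)pent-3-en-1-yl]cyclohex-2-en-1-ol | COc1cc(OC)c(OC)c(C/C=C(\C)CCC2=C(C)[C@H](O)CCC2(C)C)c1OC | intermediate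
21 | N-[(1S)-2,4,4-trimethyl-3-[(3E)-3-methyl-5-(2,3,5,6-tetramethoxyphenyl)pent-3-en-1-yl]cyclohex-2-en-1-yl]-2-nitrobenzenesulfonohydrazide | COc1cc(OC)c(OC)c(C/C=C(\C)CCC2=C(C)[C@@H](N(N)S(=O)(=O)c3ccccc3[N+](=O)[O-])CCC2(C)C)c1OC | intermediate
22 | [(1S)-2,4,4-trimethyl-3-[(3E)-3-methyl-5-(2,3,5,6-tetramethoxyphenyl)pent-3-en-1-yl]cyclohex-2-en-1-yl]diazene | COc1cc(OC)c(OC)c(C/C=C(\C)CCC2=C(C)[C@@H](N=N)CCC2(C)C)c1OC | intermediate
23 | 1,2,4,5-tetramethoxy-3-[(2E)-3-methyl-5-[(1S)-2,6,6-trimethylcyclohex-2-en-1-yl]pent-2-en-1-yl]benzene | COc1cc(OC)c(OC)c(C/C=C(\C)CC[C@@H]2C(C)=CCCC2(C)C)c1OC | intermediate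
24 | 2,5-dimethoxy-3-[(2E)-3-methyl-5-[(1S)-2,6,6-trimethylcyclohex-2-en-1-yl]pent-2-en-1-yl]cyclohexa-2,5-diene-1,4-dione | COC1=CC(=O)C(OC)=C(C/C=C(\C)CC[C@@H]2C(C)=CCCC2(C)C)C1=O | intermediate
25 | 2-hydroxy-5-methoxy-3-[(2E)-3-methyl-5-[(1S)-2,6,6-trimethylcyclohex-2-en-1-yl]pent-2-en-1-yl]cyclohexa-2,5-diene-1,4-dione | COC1=CC(=O)C(O)=C(C/C=C(\C)CC[C@@H]2C(C)=CCCC2(C)C)C1=O | target

**Step count and risks**

Total step count: 12 (steps 1–2 ring part, steps 3–7 side chain with arene, steps 8–12 after the union).
Longest linear sequence: 10 steps (steps 3–12, from 6).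

Steps most likely to fail:

Step 10. The Mitsunobu substitution at a carbinol carbon that is flanked by a fully substituted alkene may be slow, so that elimination of the activated alcohol to a diene, or loss of N2 without hydrogen transfer to the fully substituted alkene terminus, takes over. The fallback sets out from 20 and comes back at 23. Formylation with acetic formic anhydride (made in the flask from HCO2H and Ac2O) and pyridine should give (1R)-2,4,4-trimethyl-3-[(3E)-3-methyl-5-(2,3,5,6-tetramethoxyphenyl)pent-3-en-1-yl]cyclohex-2-en-1-yl formate F1. With Pd(OAc)2 (cat.) and PBu3 in warm dioxane, zerovalent palladium formed in the flask should ionise the formate with inversion, and decarboxylation of the palladium-bound formate gives a palladium hydride. This is expected to deliver hydrogen to the more substituted allyl terminus (ring C1) from the metal face, the same face as in the diazene route, to give 23 (formate hydrogenolysis of an allylic ester).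

Step 12. Hydrolysis may fail to discriminate between the two methoxy groups or run on to the dihydroxyquinone, and the acid may promote cyclisation of the freed hydroxyl onto the side-chain alkene. The fallback sets out from 24 and comes back at 25. Exhaustive hydrolysis with aqueous NaOH in ethanol under N2, followed by acidification with HCl, should give 2,5-dihydroxy-3-[(2E)-3-methyl-5-[(1S)-2,6,6-trimethylcyclohex-2-en-1-yl]pent-2-en-1-yl]cyclohexa-2,5-diene-1,4-dione F2. One equivalent of Me3SiCHN2 in methanol–toluene at 0 °C should then methylate the less hindered hydroxyl, the one next to the ring CH, to give 25 without any acid.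

Step 8. Addition to the carbonyl, which lies between a quaternary carbon and a methyl-bearing alkene carbon, may be slower than proton abstraction from the ring CH2 next to the enol ether or than decay of the organolithium. The fallback sets out from 5 and 16 and comes back at 19. LiN(iPr)2 in THF at −78 °C and then PhNTf2 should convert 5 through its extended enolate into 3-(2-methylpropoxy)-2,6,6-trimethylcyclohexa-1,3-dien-1-yl trifluoromethanesulfonate F3. Zinc dust with LiCl in THF should insert into 16 to give iodo[(3E)-3-methyl-5-(2,3,5,6-tetramethoxyphenyl)pent-3-en-1-yl]zinc F4. Negishi coupling of the two with PdCl2(dppf) in THF at 50 °C should give 1,2,4,5-tetramethoxy-3-[(2E)-3-methyl-5-[3-(2-methylpropoxy)-2,6,6-trimethylcyclohexa-1,3-dien-1-yl]pent-2-en-1-yl]benzene F5, and dilute HCl in THF hydrolyses this dienol ether to 19.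

Further compounds
F1 | step 10 | (1R)-2,4,4-trimethyl-3-[(3E)-3-methyl-5-(2,3,5,6-tetramethoxyphenyl)pent-3-en-1-yl]cyclohex-2-en-1-yl formate | COc1cc(OC)c(OC)c(C/C=C(\C)CCC2=C(C)[C@H](OC=O)CCC2(C)C)c1OC
F2 | step 12 | 2,5-dihydroxy-3-[(2E)-3-methyl-5-[(1S)-2,6,6-trimethylcyclohex-2-en-1-yl]pent-2-en-1-yl]cyclohexa-2,5-diene-1,4-dione | OC1=CC(=O)C(O)=C(C/C=C(\C)CC[C@@H]2C(C)=CCCC2(C)C)C1=O
F3 | step 8 | 3-(2-methylpropoxy)-2,6,6-trimethylcyclohexa-1,3-dien-1-yl trifluoromethanesulfonate | CC1=C(OS(=O)(=O)C(F)(F)F)C(C)(C)CC=C1OCC(C)C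
F4 | step 8 | iodo[(3E)-3-methyl-5-(2,3,5,6-tetramethoxyphenyl)pent-3-en-1-yl]zinc | COc1cc(OC)c(OC)c(C/C=C(\C)CC[Zn]I)c1OC
F5 | step 8 | 1,2,4,5-tetramethoxy-3-[(2E)-3-methyl-5-[3-(2-methylpropoxy)-2,6,6-trimethylcyclohexa-1,3-dien-1-yl]pent-2-en-1-yl]benzene | COc1cc(OC)c(OC)c(C/C=C(\C)CCC2=C(C)C(OCC(C)C)=CCC2(C)C)c1OC
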